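**Plan**

- Numbering: the heptane chain runs from C1 (on ring B, the 3,4-dihydroxy-5-methoxyphenyl ring) to C7 (on ring A, the 4-hydroxy-3-methoxyphenyl ring); C3 is the ketone and C5 the (R)-carbinol.
- Enabling feature: the C5 carbinol is β to the C3 carbonyl, so C3–C7 with ring A is a 3-hydroxy-5-arylpentanoate. Its 3-oxo form is a β-keto ester, a substrate class ketoreductases accept, and its ester carbon (C3) can later take up C2.
- Cuts, in retrosynthetic order: the three O–benzyl bonds together with the C1≡C2 unsaturation (one hydrogenation); the C2–C3 bond (ring B arylacetylide plus Weinreb amide); the C5–H bond (enzymatic reduction); the C3–C4 bond (ring A acid plus malonate half ester).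
- Forward: ring A acid → β-keto ester → (R)-hydroxy ester → Weinreb amide → ynone with the ring B alkyne → hydrogenation to the target. The chain is joined linearly and no ring is formed.
- Stereochemistry: the only stereocentre, C5, is set by the enzyme (hydride to the Si face of the ketone); no later step breaks a bond at C5.

Key step: step 3

Assumption: screening a commercial ketoreductase panel is taken to furnish an isopropanol-tolerant enzyme that reduces 6 to the (R)-alcohol; such panels normally contain enzymes of both facial preferences for β-keto esters.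

**Step 1**
Reactants: 1 3-(4-hydroxy-3-methoxyphenyl)propanoic acid (dihydroferulic acid)
Product: 2 3-(4-benzyloxy-3-methoxyphenyl)propanoic acid
Conditions: BnBr (1.2 equiv), NaOH (2.5 equiv), EtOH/H2O, reflux; then 2 M HCl
Reagents that add atoms: benzyl bromide, BrCc1ccccc1
Why: Williamson ether synthesis, in which the phenoxide is far more nucleophilic than the carboxylate in aqueous ethanolic NaOH and any benzyl ester formed is saponified in the same hot alkaline medium, so only the phenol ends up benzylated.

**Step 2**
Reactants: 2 3-(4-benzyloxy-3-methoxyphenyl)propanoic acid; 3 potassium ethyl malonate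
Product: 6 ethyl 5-(4-benzyloxy-3-methoxyphenyl)-3-oxopentanoate, via acyl imidazole 4 (not isolated), via acylmalonic half ester 5 (not isolated)
Conditions: CDI (1.2 equiv), THF, rt; then 3 (2 equiv), MgCl2 (1.5 equiv), THF, rt → 50 °C; 1 M HCl work-up
Reagents that add atoms: none
Why: Masamune–Brooks β-keto ester synthesis, in which the acyl imidazole C-acylates the magnesium enolate of the malonate half ester and the adduct loses CO2 under near-neutral conditions that leave the benzyl ether untouched.

**Step 3**
Reactants: 6 ethyl 5-(4-benzyloxy-3-methoxyphenyl)-3-oxopentanoate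
Product: 7 ethyl (R)-5-(4-benzyloxy-3-methoxyphenyl)-3-hydroxypentanoate
Conditions: (R)-selective ketoreductase (panel hit), NADP+ (cat.), iPrOH (20% v/v), KH2PO4/K2HPO4 buffer (0.1 M, pH 7.0), MgSO4 (2 mM), 30 °C
Reagents that add atoms: none
Why: The ketoreductase binds 6 with the ester arm and the arylethyl arm in its two different pockets and transfers the hydride of enzyme-bound NADPH to the Si face of the ketone carbon that becomes C5 while an active-site acid protonates the oxygen, and the same enzyme returns NADP+ to NADPH by oxidising isopropanol to acetone. The closest known reaction type is the ketoreductase (alcohol dehydrogenase) reduction of 3-oxo-5-arylpentanoates and related β-keto esters. No ring is closed. The new C5 stereocentre is under catalyst control by the chiral active site, the enzyme being chosen from a panel for the (R)-alcohol, which matters because the ketone is flanked by two unbranched methylene chains that offer little steric bias to small reagents. The step needs enantiofacial selectivity and chemoselectivity for the ketone over the ester; the first rests on the different polarity and length of the CH2CO2Et and CH2CH2Ar arms and the second on the inability of the enzyme to reduce esters, while neutral buffer at 30 °C spares the benzyl ether and the elimination-prone β-hydroxy ester. The large excess of isopropanol should drive the equilibrium to the alcohol.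

**Step 4**
Reactants: 7 ethyl (R)-5-(4-benzyloxy-3-methoxyphenyl)-3-hydroxypentanoate
Product: 8 (R)-5-(4-benzyloxy-3-methoxyphenyl)-3-hydroxy-N-methoxy-N-methylpentanamide
Conditions: MeNHOMe·HCl (2.5 equiv), iPrMgCl (6 equiv), THF, −20 → 0 °C; aq. NH4Cl
Reagents that add atoms: N,O-dimethylhydroxylamine hydrochloride, CNOC.Cl
Why: Weinreb amide formation by aminolysis of the ester with the chloromagnesium amide made from the amine salt and iPrMgCl, in which the hydroxyl sits as its magnesium alkoxide, the low temperature disfavours β-elimination and no bond at the stereocentre is broken.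

**Step 5**
Reactants: 9 3,4-dihydroxy-5-methoxybenzaldehyde (5-hydroxyvanillin)
Product: 10 3,4-bis(benzyloxy)-5-methoxybenzaldehyde
Conditions: BnBr (2.4 equiv), K2CO3 (3 equiv), DMF, 60 °C
Reagents that add atoms: benzyl bromide, BrCc1ccccc1
Why: Williamson etherification of both catechol hydroxyls by SN2 attack of the phenoxides on benzyl bromide, the non-enolisable aldehyde being inert to K2CO3.

**Step 6**
Reactants: 10 3,4-bis(benzyloxy)-5-methoxybenzaldehyde
Product: 11 1,2-bis(benzyloxy)-5-ethynyl-3-methoxybenzene
Conditions: dimethyl (1-diazo-2-oxopropyl)phosphonate (1.3 equiv), K2CO3 (2 equiv), MeOH/THF, 0 °C → rt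
Reagents that add atoms: dimethyl (1-diazo-2-oxopropyl)phosphonate, CC(=O)C(=[N+]=[N-])P(=O)(OC)OC
Why: Ohira–Bestmann variant of the Seyferth–Gilbert homologation, in which methanolysis of the acetyl group releases the diazomethylphosphonate anion that olefinates the non-enolisable aryl aldehyde, and loss of N2 with a 1,2-hydrogen shift gives the terminal alkyne.

**Step 7**
Reactants: 8 (R)-5-(4-benzyloxy-3-methoxyphenyl)-3-hydroxy-N-methoxy-N-methylpentanamide; 11 1,2-bis(benzyloxy)-5-ethynyl-3-methoxybenzene
Product: 14 (R)-1-[3,4-bis(benzyloxy)-5-methoxyphenyl]-7-(4-benzyloxy-3-methoxyphenyl)-5-hydroxyhept-1-yn-3-one, via lithium arylacetylide 12 (not isolated), via dilithium hemiaminal adduct 13 (not isolated)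
Conditions: 11 (2.6 equiv), n-BuLi (2.5 equiv), THF, −78 °C; then 8, −78 → 0 °C; poured into cold 0.5 M HCl
Reagents that add atoms: none
Why: Acylation of a lithium acetylide by a Weinreb amide, in which one equivalent of 12 deprotonates the hydroxyl and a second adds to the amide to give a chelated tetrahedral adduct that holds until the cold acidic quench, so a single addition forges C2–C3, the acid protonates the released amine before it can add to the ynone, and C5 is untouched.

**Step 8**
Reactants: 14 (R)-1-[3,4-bis(benzyloxy)-5-methoxyphenyl]-7-(4-benzyloxy-3-methoxyphenyl)-5-hydroxyhept-1-yn-3-one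
Product: 15 (R)-1-(3,4-dihydroxy-5-methoxyphenyl)-5-hydroxy-7-(4-hydroxy-3-methoxyphenyl)heptan-3-one
Conditions: H2 (1 atm), 10% Pd/C, EtOAc/EtOH, rt
Reagents that add atoms: none
Why: Heterogeneous hydrogenation over Pd/C saturates the conjugated triple bond to the C1–C2 ethylene and cleaves the three aryl benzyl ethers by hydrogenolysis, while the dialkyl ketone and the non-benzylic secondary alcohol at C5 are inert.

**Compound list**

1 | 3-(4-hydroxy-3-methoxyphenyl)propanoic acid (dihydroferulic acid) | COc1cc(CCC(=O)O)ccc1O | starting material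
2 | 3-(4-benzyloxy-3-methoxyphenyl)propanoic acid | COc1cc(CCC(=O)O)ccc1OCc1ccccc1 | intermediate
3 | potassium ethyl malonate (potassium 3-ethoxy-3-oxopropanoate) | CCOC(=O)CC(=O)[O-].[K+] | starting material
4 | 1-[3-(4-benzyloxy-3-methoxyphenyl)propanoyl]imidazole | COc1cc(CCC(=O)n2ccnc2)ccc1OCc1ccccc1 | intermediate
5 | 5-(4-benzyloxy-3-methoxyphenyl)-2-(ethoxycarbonyl)-3-oxopentanoic acid (present as its magnesium chelate) | CCOC(=O)C(C(=O)O)C(=O)CCc1ccc(OCc2ccccc2)c(OC)c1 | intermediate
6 | ethyl 5-(4-benzyloxy-3-methoxyphenyl)-3-oxopentanoate | CCOC(=O)CC(=O)CCc1ccc(OCc2ccccc2)c(OC)c1 | intermediate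
7 | ethyl (R)-5-(4-benzyloxy-3-methoxyphenyl)-3-hydroxypentanoate | CCOC(=O)C[C@H](O)CCc1ccc(OCc2ccccc2)c(OC)c1 | intermediate
8 | (R)-5-(4-benzyloxy-3-methoxyphenyl)-3-hydroxy-N-methoxy-N-methylpentanamide | CON(C)C(=O)C[C@H](O)CCc1ccc(OCc2ccccc2)c(OC)c1 | intermediate
9 | 3,4-dihydroxy-5-methoxybenzaldehyde (5-hydroxyvanillin) | COc1cc(C=O)cc(O)c1O | starting material
10 | 3,4-bis(benzyloxy)-5-methoxybenzaldehyde | COc1cc(C=O)cc(OCc2ccccc2)c1OCc1ccccc1 | intermediate
11 | 1,2-bis(benzyloxy)-5-ethynyl-3-methoxybenzene | COc1cc(C#C)cc(OCc2ccccc2)c1OCc1ccccc1 | intermediate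
12 | lithium [3,4-bis(benzyloxy)-5-methoxyphenyl]acetylide | [Li]C#Cc1cc(OC)c(OCc2ccccc2)c(OCc2ccccc2)c1 | intermediate
13 | dilithium salt of the C3 hemiaminal adduct of 8 and 12 (C5 alkoxide, C3 N-methoxy-N-methyl hemiaminal alkoxide) | CON(C)C([O-])(C#Cc1cc(OC)c(OCc2ccccc2)c(OCc2ccccc2)c1)C[C@H]([O-])CCc1ccc(OCc2ccccc2)c(OC)c1.[Li+].[Li+] | intermediate
14 | (R)-1-[3,4-bis(benzyloxy)-5-methoxyphenyl]-7-(4-benzyloxy-3-methoxyphenyl)-5-hydroxyhept-1-yn-3-one | COc1cc(C#CC(=O)C[C@H](O)CCc2ccc(OCc3ccccc3)c(OC)c2)cc(OCc2ccccc2)c1OCc1ccccc1 | intermediate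
15 | (R)-1-(3,4-dihydroxy-5-methoxyphenyl)-5-hydroxy-7-(4-hydroxy-3-methoxyphenyl)heptan-3-one | COc1cc(CC[C@@H](O)CC(=O)CCc2cc(O)c(O)c(OC)c2)ccc1O | target

**Step count and risks**

Total step count: 8. Longest linear sequence: 6 (steps 1, 2, 3, 4, 7 and 8); the ring B alkyne is made in 2 steps (5 and 6) and joins at step 7.

Steps most likely to fail:

1. Step 3. The lipophilic substrate may bind or dissolve poorly, so conversion could stall, or no enzyme of the panel may give sufficient facial selectivity. Fallback: biocatalysis is replaced by chelation-controlled homogeneous asymmetric hydrogenation (Noyori) of keto ester 6 with RuCl2[(R)-BINAP] under H2 in EtOH. By the established model for β-keto esters this should deliver the (R)-alcohol, and the aryl benzyl ether is not cleaved by this catalyst. The detour sets out from 6 and comes back at 7; it makes no new compound (F0).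

2. Step 7. Addition next to the lithium alkoxide may be sluggish, the released N,O-dimethylhydroxylamine may add to the ynone during the quench, or the hydroxy ynone may close by oxa-Michael addition to a dihydropyranone. Fallback: the sp carbon nucleophile is replaced by an sp3 one, so that no ynone is ever formed. The fallback sets out from aldehyde 10 and amide 8 and comes back at target 15.
   - Wittig methylenation of 10 (Ph3PCH3Br, KOtBu, THF) should give the styrene 1,2-bis(benzyloxy)-5-ethenyl-3-methoxybenzene F1.
   - Hydroboration–oxidation (9-BBN, THF; NaOH, H2O2) should give 2-[3,4-bis(benzyloxy)-5-methoxyphenyl]ethanol F2.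
   - Appel bromination (CBr4, PPh3, CH2Cl2) should give 1,2-bis(benzyloxy)-5-(2-bromoethyl)-3-methoxybenzene F3.
   - Mg turnings in THF should convert it into 2-[3,4-bis(benzyloxy)-5-methoxyphenyl]ethylmagnesium bromide F4.
   - About three equivalents of F4 added to 8 at 0 °C should give (R)-1-[3,4-bis(benzyloxy)-5-methoxyphenyl]-7-(4-benzyloxy-3-methoxyphenyl)-5-hydroxyheptan-3-one F5.
   - Hydrogenolysis of its three benzyl ethers (H2, Pd/C, EtOAc/EtOH) leads to 15.

3. Step 4. Under the strongly basic magnesium amide the β-alkoxide may be lost by elimination to the unsaturated amide, retro-aldol cleavage may occur, or aminolysis may stay incomplete. Fallback: direct aminolysis is replaced by hydrolysis and carbodiimide coupling. From 7, LiOH in THF/H2O at 0 °C should give (R)-5-(4-benzyloxy-3-methoxyphenyl)-3-hydroxypentanoic acid F6. This is coupled with N,O-dimethylhydroxylamine hydrochloride using EDC·HCl, HOBt and N-methylmorpholine in CH2Cl2, coming back to the route at 8.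

**Further compounds**

F0 | step 3 | none | none
F1 | step 7 | 1,2-bis(benzyloxy)-5-ethenyl-3-methoxybenzene | COc1cc(C=C)cc(OCc2ccccc2)c1OCc1ccccc1
F2 | step 7 | 2-[3,4-bis(benzyloxy)-5-methoxyphenyl]ethanol | COc1cc(CCO)cc(OCc2ccccc2)c1OCc1ccccc1
F3 | step 7 | 1,2-bis(benzyloxy)-5-(2-bromoethyl)-3-methoxybenzene | COc1cc(CCBr)cc(OCc2ccccc2)c1OCc1ccccc1
F4 | step 7 | 2-[3,4-bis(benzyloxy)-5-methoxyphenyl]ethylmagnesium bromide | COc1cc(CC[Mg]Br)cc(OCc2ccccc2)c1OCc1ccccc1
F5 | step 7 | (R)-1-[3,4-bis(benzyloxy)-5-methoxyphenyl]-7-(4-benzyloxy-3-methoxyphenyl)-5-hydroxyheptan-3-one | COc1cc(CCC(=O)C[C@H](O)CCc2ccc(OCc3ccccc3)c(OC)c2)cc(OCc2ccccc2)c1OCc1ccccc1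
F6 | step 4 | (R)-5-(4-benzyloxy-3-methoxyphenyl)-3-hydroxypentanoic acid | OC(=O)C[C@H](O)CCc1ccc(OCc2ccccc2)c(OC)c1
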